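## Structural features

Diplotrin A is a flavone: ring A is fused to the pyranone ring C through C4a–C8a, and ring B is attached to C2 by the single bond C2–C1'. The molecule has no stereocentre, so no neighbouring stereocentres need to be controlled; the whole problem is the placement and differentiation of seven oxygens. Ring A carries three contiguous oxygens (O1 on C8a, methoxy groups on C8 and C7) while C5 and C6 are unsubstituted. Ring C carries a methoxy group on C3 next to the C4 carbonyl, and ring B is a 4'-methoxy-2',5'-hydroquinone. The hydroquinone is the fragile part, since air, base or any oxidant turns it into the quinone, and its two free hydroxyl groups must be told apart from four methyl ethers elsewhere. The real difficulties are therefore a regiodefined 1,2,3-trioxygenated ring A with two free CH positions, and the release of only the two para-related oxygens of ring B at the end. The key step exploits the run C8a(O)–C8(OMe)–C7(OMe), which is the O=C–C(OMe)=C(OMe) unit of a cyclobutenone made from dimethyl squarate; C6 is the fourth ring carbon, and C5, C4a and the C4 carbonyl come from a β-stannyl enone.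

## Logic of the disconnections

**18 ⇒ 17 ⇒ 16.** The two free hydroxyl groups of ring B are taken back to methyl ethers: 18 comes from 17 by reduction, and 17 from 16 by exchange of the C2'–OMe and C5'–OMe bonds for carbonyl groups. The cut is made here because the hydroquinone should exist only in the last flask, and because a para relationship is the one feature an oxidant can recognise among six methyl ethers. The gain is that no protecting group is introduced, carried or differentiated anywhere in the route. The demand on the forward step is chemoselectivity: electron transfer must come from ring B only, and the 4'-methoxy group, ring A and the C3 enol ether must survive.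

**16 ⇒ 15.** O1–C2 is cut, which opens ring C to the 1,3-diketone 15. This is the classical flavone disconnection; it leaves rings A and B joined by a three-carbon chain in which C3 already holds its methoxy group. The forward cyclodehydration requires that only one aryl ketone has an ortho phenol. In 15 the ortho oxygen of ring B is a methyl ether, so closure can only lead to 16.

**15 ⇒ 3 + 11.** Ring A is taken apart at C5–C6 and C4a–C8a. The carbonyl carbon of 3 becomes C8a and its oxygen becomes O1, the two methoxy-bearing alkene carbons become C8 and C7, and the chlorine-bearing carbon becomes C6. The tin-bearing carbon of 11 becomes C5 and the carbon α to the enone carbonyl becomes C4a. The gain is large: a trioxygenated benzene ring is reduced to a four-membered ring in which every oxygen already sits on its carbon, plus a linear stannane. The regiochemistry of ring A needs no directing group because it follows from which atoms are bonded in 3. The forward step demands coupling at the carbon that carried chlorine, a ring opening that can reach the inward ketene, and a stannane whose acidic diketone does not stop the palladium cycle.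

**11 ⇒ 9 + 10 (10 from 6).** The bond between the methoxy-bearing carbon (future C3) and the enone carbonyl (future C4) is cut, giving the ketone 9 and the acyl chloride 10, which is made in the flask from 6. The cut is placed here because 9 has a single enolisable position, so the enolate is unambiguous, and because ring B and its ketone then come from one cheap arene. The forward step must acylate at carbon and not at oxygen, and must not expose the vinyl–tin bond to strong acid.

**9 ⇒ 7 + 8.** The aryl–carbonyl bond (future C1'–C2) is cut. Both partners are commercial, and all three oxygens of ring B and the C3 methoxy group arrive in one step. The forward acylation must go to the position para to one methoxy group and ortho to another, which is the innate preference of 7.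

**6 ⇒ 5 ⇒ 4.** The C–CO2H bond is cut to 5 and carbon dioxide, and 5 is traced to 4 by tin–lithium exchange. A stannylcupration of a free alkynoic acid was set aside because the acidic proton would consume the cuprate, and an ester would cost a hydrolysis step. Compound 4 carries the E geometry from the bottle; the forward step only has to retain it.

**3 ⇒ 2 ⇒ 1.** The C–Cl bond is traced to a C–OH bond and this to one carbonyl group of the symmetric 1. The gain is a one-carbon desymmetrisation of a commercial C4 unit. The forward steps must stop at mono-reduction and must replace the hydroxyl group without acid, because acid makes 2 lose methanol and collapse to a cyclobutenedione.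

## Other disconnections considered

**Alternative 1:** The cut is in ring B, at C1'–C2' and C5'–C6'.
- **Forward key step:** 4-methoxy-2-(tert-butyldimethylsiloxy)furan A1 would add as the diene across the alkyne of 2-ethynyl-3,7,8-trimethoxy-4H-chromen-4-one A2. The oxygen bridge of the adduct would open at the siloxy-bearing carbon and the ring would aromatise to 2-[2-(tert-butyldimethylsiloxy)-5-hydroxy-4-methoxyphenyl]-3,7,8-trimethoxy-4H-chromen-4-one A3, one desilylation from 18.
- **In its favour:** The regiochemistry is electronically matched, since C5 of A1 is the nucleophilic end of the siloxydiene and the terminal alkyne carbon of A2 is the electrophilic end of a vinylogous ynone. Ring B is born with its three oxygens already differentiated, so no oxidation is needed at the end. On this point the alternative is better than the chosen plan, whose last step has to distinguish methyl ethers.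
- **Against it:** The alkyne is activated only through the C2=C3 bond, into which the 3-methoxy group donates, so A2 should be a poor dienophile. Heat or a Lewis acid would be needed, and the acid-labile A1 tolerates neither well; desilylation, or a Michael addition without ring closure, are likely diversions. The cut also leaves the whole chromone, with the contiguously oxygenated ring A and an ethynyl group on C2, to be made beforehand.
- **Comparison:** Structurally the chosen plan builds the hard ring and buys the easy one, and the alternative does the reverse. Mechanistically both end in an aromatisation that makes the pericyclic step irreversible; the alternative draws its regiochemistry from polarisation, the chosen plan from connectivity, which is the stronger guarantee. In step count the alternative should be longer once A2 is included, although its sequence after the key step (one step) is shorter.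

**Alternative 2:** The cut is on both sides of C4 (C4a–C4 and C3–C4), so that C4 becomes carbon monoxide.
- **Forward key step:** Pd(dba)2 with Xantphos would insert into the C–I bond of 1-iodo-3,4-dimethoxy-2-(methoxymethoxy)benzene A4, CO would give the aroylpalladium species, and the magnesium enolate of ketone 9 (MgCl2, NEt3) would be acylated to 1-[3,4-dimethoxy-2-(methoxymethoxy)phenyl]-2-methoxy-3-(2,4,5-trimethoxyphenyl)propane-1,3-dione A5. Acid would then remove the methoxymethyl group and close ring C to 16 in one operation.
- **In its favour:** A5 is the O-protected form of 15, so this plan shares 9, 16 and the end game with the chosen plan. A4 should be reachable in two steps from a commercial dimethoxyphenol by ortho-lithiation and iodination. No tin reagent and no labile chlorocyclobutenone are needed. On step economy (about six steps against eight) and on the handling of reagents this alternative is the better one; on the end game the two are equal.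
- **Against it:** The nucleophile is an α-methoxy ketone leading to a 2-substituted diketone, a more hindered case than the methyl ketones and malonates on which this three-component coupling is usually run. The aroylpalladium intermediate is flanked by an ortho alkoxy group. Direct α-arylation without CO, O-acylation of the enolate and retro-Claisen cleavage of the product are the competing processes.
- **Comparison:** The alternative buys the oxygen pattern of ring A, and the chosen plan makes it. The chosen plan is kept because the substitution of ring A is dictated by the mechanism and the approach would extend to patterns for which no phenol is sold. For this particular target the alternative is the more practical route.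

**Alternative 3:** The cut is at C3–C4 and O1–C2, which takes ring C apart into an aldehyde and an alkyne.
- **Forward key step:** [Cp*RhCl2]2 with Cu(OAc)2 as oxidant would activate the formyl C–H bond of 2-hydroxy-3,4-dimethoxybenzaldehyde A6 with the help of the phenoxide. The aryl ynol ether 1,4-bis(benzyloxy)-2-methoxy-5-(methoxyethynyl)benzene A7 would insert into the acyl–rhodium bond, and C–O reductive elimination would give 2-[2,5-bis(benzyloxy)-4-methoxyphenyl]-3,7,8-trimethoxy-4H-chromen-4-one A8. Hydrogenolysis would convert A8 into 18.
- **In its favour:** It is the most convergent of the four plans: ring C is closed with all its substituents in one catalytic step and without a diketone intermediate. Ring A comes from the commercial aldehyde A6. Both the aryl group and the polarisation of the ynol ether should send rhodium to the aryl-bearing carbon, which is the wanted regiochemistry. The benzyl ethers allow a reductive last step that is gentler than a cerium oxidation. On convergence and on the end game this alternative is the better one.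
- **Against it:** A7 is an electron-rich ynol ether that needs several steps and is prone to hydration or addition of acetic acid under the hot copper-acetate conditions. The electron-rich salicylaldehyde may be oxidised or decarbonylated. The regiochemistry, however plausible, rests on catalyst control for an alkyne class on which this annulation is not established.
- **Comparison:** Every bond of the chosen plan is fixed by connectivity, whereas the key bond set of the alternative depends on the selectivity of an insertion. In step count the two plans should be similar once A7 is included.

Key step: step 6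

Assumption: compounds 11 to 15 are drawn as diketo forms although they should exist largely as enols, their sp3 centres and those of 2 and 3 are racemic and without consequence because 18 is achiral, and 4 is taken as a purchased reagent.

## Route

Step 1
Reactants: 1 dimethyl squarate (3,4-dimethoxycyclobut-3-ene-1,2-dione)
Product: 2 4-hydroxy-2,3-dimethoxycyclobut-2-en-1-one (racemic)
Conditions: LiAlH(OtBu)3 (1.05 equiv), THF, −78 °C; pH 7 phosphate buffer
Reagents that add atoms: none
Why: 1,2-Hydride reduction of one of the two equivalent carbonyl groups; the aluminium alkoxide formed is no longer part of a vinylogous anhydride and should resist a second reduction at −78 °C, and the neutral work-up avoids the acid-promoted loss of methanol. The new centre is racemic and is destroyed in step 6.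

Step 2
Reactants: 2 4-hydroxy-2,3-dimethoxycyclobut-2-en-1-one
Product: 3 4-chloro-2,3-dimethoxycyclobut-2-en-1-one (racemic)
Conditions: Ph3PCl2, imidazole, CH2Cl2, −20 → 0 °C; used without storage
Reagents that add atoms: dichlorotriphenylphosphorane, ClP(Cl)(c1ccccc1)(c1ccccc1)c1ccccc1
Why: Appel-type deoxychlorination: the alcohol becomes an alkoxyphosphonium ion, which chloride displaces at a carbon that is both allylic and α to the carbonyl group. The buffered, non-acidic medium should keep the enol ether system from ionising.

Step 3
Reactants: 4 (E)-1,2-bis(tributylstannyl)ethene
Product: 6 (E)-3-(tributylstannyl)prop-2-enoic acid, via vinyllithium 5 (not isolated)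
Conditions: n-BuLi (1.0 equiv), THF, −78 °C; then CO2 (excess), −78 → 0 °C; cold dilute HCl to pH 3–4
Reagents that add atoms: carbon dioxide, O=C=O
Why: Tin–lithium exchange of one stannyl group followed by carboxylation of the vinyllithium; both events proceed with retention, so the E geometry of 4 is carried into 6. The electron-poor vinyl–tin bond should survive the brief, mild acidification.

Step 4
Reactants: 7 1,2,4-trimethoxybenzene; 8 methoxyacetyl chloride
Product: 9 2-methoxy-1-(2,4,5-trimethoxyphenyl)ethan-1-one
Conditions: AlCl3 (1.2 equiv), CH2Cl2, 0 °C
Reagents that add atoms: none
Why: Friedel–Crafts acylation; the position para to the C2 methoxy group and ortho to the C4 methoxy group of 7 is the most nucleophilic unhindered site, which gives the 2,4,5-pattern. The low temperature limits demethylation ortho to the new ketone.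

Step 5
Reactants: 6 (E)-3-(tributylstannyl)prop-2-enoic acid; 9 2-methoxy-1-(2,4,5-trimethoxyphenyl)ethan-1-one
Product: 11 (E)-2-methoxy-5-(tributylstannyl)-1-(2,4,5-trimethoxyphenyl)pent-4-ene-1,3-dione, via acid chloride 10 (not isolated)
Conditions: 6, 1-chloro-N,N,2-trimethylprop-1-en-1-amine, CH2Cl2, 0 °C → rt; then 9, MgBr2·OEt2, i-Pr2NEt, CH2Cl2, 0 °C → rt
Reagents that add atoms: none
Why: The acid chloride is formed under neutral conditions (the by-product is an amide, so no HCl reaches the vinylstannane) and acylates the chelated magnesium enolate obtained by soft enolisation of the α-methoxy ketone (Claisen-type C-acylation). The magnesium diketonate of the product is protected from a second acylation, and the E alkene is not touched; the new CH(OMe) centre is enolisable and racemic.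

Step 6
Reactants: 3 4-chloro-2,3-dimethoxycyclobut-2-en-1-one; 11 (E)-2-methoxy-5-(tributylstannyl)-1-(2,4,5-trimethoxyphenyl)pent-4-ene-1,3-dione
Product: 15 1-(2-hydroxy-3,4-dimethoxyphenyl)-2-methoxy-3-(2,4,5-trimethoxyphenyl)propane-1,3-dione, via 4-alkenylcyclobutenone 12 (not isolated), via dienylketene 13 (not isolated), via cyclohexadienone 14 (not isolated)
Conditions: Pd2(dba)3 (2.5 mol %), tri(2-furyl)phosphine (10 mol %), 1,4-dioxane, 50 °C; then 100 °C
Reagents that add atoms: none
Why: Zerovalent palladium inserts into the C4–Cl bond of 3, which is activated as both allylic and α-keto; the alkenyl group of 11 is transferred from tin with retention of the E geometry, and reductive elimination at the unsubstituted terminus gives 12 with the new C5–C6 bond (Stille coupling). On heating, 12 undergoes a thermal conrotatory 4π opening of the bond between the carbonyl carbon and C4 to give the dienylketene 13. A thermal disrotatory 6π electrocyclisation then joins the ketene carbon to the carbon α to the enone carbonyl (C8a–C4a) and closes ring A as the dienone 14, which enolises to the hydrogen-bonded phenol 15. The closest known reaction type is the palladium-catalysed coupling of 4-chlorocyclobutenones with alkenylstannanes followed by thermal ring expansion to phenols; the dialkoxy chloride and the diketone-bearing stannane are new members of that class. No stereocentre is created: C4 of 12 and the sp3 ring carbon of 14 disappear on ring opening and enolisation, and the CH(OMe) centre remains enolisable. The step needs coupling at C4 and not at the methoxy-bearing allyl terminus C2, which the lack of substitution at C4 should secure. It also needs the ring opening that turns the alkenyl group inward; only that ketene can cyclise, while the outward isomer recloses to 12 and is recycled. The substitution of ring A follows from connectivity alone: the carbonyl oxygen of 3 becomes the phenol on C8a, flanked by the methoxy groups on C8 and C7. Aromatisation and the hydrogen bond to the C4 ketone should make the sequence irreversible.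

Step 7
Reactants: 15 1-(2-hydroxy-3,4-dimethoxyphenyl)-2-methoxy-3-(2,4,5-trimethoxyphenyl)propane-1,3-dione
Product: 16 3,7,8-trimethoxy-2-(2,4,5-trimethoxyphenyl)-4H-chromen-4-one
Conditions: H2SO4 (cat.), AcOH, 90 °C
Reagents that add atoms: none
Why: Acid-catalysed cyclodehydration of an ortho-hydroxyaryl 1,3-diketone, the closing stage of a Baker–Venkataraman flavone synthesis: the phenol adds to the ring B ketone and the hemiketal loses water to give the chromone (O1–C2). Only ring A carries a free phenol, so closure in the other direction is excluded.

Step 8
Reactants: 16 3,7,8-trimethoxy-2-(2,4,5-trimethoxyphenyl)-4H-chromen-4-one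
Product: 18 diplotrin A, via flavone quinone 17 (not isolated)
Conditions: (NH4)2Ce(NO3)6 (2.5 equiv), MeCN/H2O, 0 °C; then EtOAc, aq. Na2S2O4, rt, under argon
Reagents that add atoms: water, O
Why: Oxidative demethylation: the tetravalent cerium salt takes an electron from the most electron-rich arene (ring B), water attacks the methoxy-bearing carbons C2' and C5', and methanol is lost, so the para pair becomes the quinone 17. The 4'-methoxy group has no para oxygen partner and ring A is deactivated by the C4 carbonyl, so both should remain. Na2S2O4 then reduces the crude quinone to the hydroquinone, which keeps 17 away from light and nucleophiles.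

## Compound list

1 | dimethyl squarate (3,4-dimethoxycyclobut-3-ene-1,2-dione) | COC1=C(OC)C(=O)C1=O | starting material
2 | 4-hydroxy-2,3-dimethoxycyclobut-2-en-1-one (racemic) | COC1=C(OC)C(O)C1=O | intermediate
3 | 4-chloro-2,3-dimethoxycyclobut-2-en-1-one (racemic) | COC1=C(OC)C(Cl)C1=O | intermediate
4 | (E)-1,2-bis(tributylstannyl)ethene | CCCC[Sn](CCCC)(CCCC)/C=C/[Sn](CCCC)(CCCC)CCCC | starting material
5 | (E)-2-(tributylstannyl)vinyllithium (not isolated) | CCCC[Sn](CCCC)(CCCC)/C=C/[Li] | intermediate
6 | (E)-3-(tributylstannyl)prop-2-enoic acid | CCCC[Sn](CCCC)(CCCC)/C=C/C(=O)O | intermediate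
7 | 1,2,4-trimethoxybenzene | COc1ccc(OC)c(OC)c1 | starting material
8 | methoxyacetyl chloride | COCC(=O)Cl | starting material
9 | 2-methoxy-1-(2,4,5-trimethoxyphenyl)ethan-1-one | COCC(=O)c1cc(OC)c(OC)cc1OC | intermediate
10 | (E)-3-(tributylstannyl)prop-2-enoyl chloride (not isolated) | CCCC[Sn](CCCC)(CCCC)/C=C/C(=O)Cl | intermediate
11 | (E)-2-methoxy-5-(tributylstannyl)-1-(2,4,5-trimethoxyphenyl)pent-4-ene-1,3-dione (racemic at C2, enolisable) | CCCC[Sn](CCCC)(CCCC)/C=C/C(=O)C(OC)C(=O)c1cc(OC)c(OC)cc1OC | intermediate
12 | 2,3-dimethoxy-4-[(E)-4-methoxy-3,5-dioxo-5-(2,4,5-trimethoxyphenyl)pent-1-en-1-yl]cyclobut-2-en-1-one (mixture of diastereomers, not isolated) | COC1=C(OC)C(/C=C/C(=O)C(OC)C(=O)c2cc(OC)c(OC)cc2OC)C1=O | intermediate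
13 | (3E,5E)-2,3,8-trimethoxy-9-(2,4,5-trimethoxyphenyl)nona-1,3,5-triene-1,7,9-trione (racemic, not isolated) | O=C=C(OC)/C(OC)=C\C=C\C(=O)C(OC)C(=O)c1cc(OC)c(OC)cc1OC | intermediate
14 | 2,3-dimethoxy-6-[2-methoxy-3-oxo-3-(2,4,5-trimethoxyphenyl)propanoyl]cyclohexa-2,4-dien-1-one (mixture of diastereomers, not isolated) | O=C1C(OC)=C(OC)C=CC1C(=O)C(OC)C(=O)c1cc(OC)c(OC)cc1OC | intermediate
15 | 1-(2-hydroxy-3,4-dimethoxyphenyl)-2-methoxy-3-(2,4,5-trimethoxyphenyl)propane-1,3-dione (racemic, enolisable) | COc1ccc(C(=O)C(OC)C(=O)c2cc(OC)c(OC)cc2OC)c(O)c1OC | intermediate
16 | 3,7,8-trimethoxy-2-(2,4,5-trimethoxyphenyl)-4H-chromen-4-one | COc1cc(OC)c(-c2oc3c(OC)c(OC)ccc3c(=O)c2OC)cc1OC | intermediate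
17 | 2-methoxy-5-(3,7,8-trimethoxy-4-oxo-4H-chromen-2-yl)cyclohexa-2,5-diene-1,4-dione (not isolated) | COC1=CC(=O)C(c2oc3c(OC)c(OC)ccc3c(=O)c2OC)=CC1=O | intermediate
18 | diplotrin A, 2-(2,5-dihydroxy-4-methoxyphenyl)-3,7,8-trimethoxy-4H-chromen-4-one | COc1cc(O)c(-c2oc3c(OC)c(OC)ccc3c(=O)c2OC)cc1O | target

## Step count and least certain steps

Total step count: 8 steps. Longest linear sequence: 5 steps (7 and 8 → 9 → 11 → 15 → 16 → 18, steps 4 to 8; the branches from 1 and from 4 are equally long).

**Step 6 (key step).** The most likely failure is slow transfer of the electron-poor, chelating alkenyl group from tin. The cyclobutenonyl-palladium intermediate would then decay by loss of chloromethane, reduction or homocoupling, and 11 could lose tin by protonation from its own acidic enol. A proton shift in 12 that competes with ring opening is the second concern. The fallback keeps the same two bonds but moves the diketone out of the palladium step; it sets out from 5 and 3 and comes back at 15. Vinyllithium 5 would be acylated with N,2-dimethoxy-N-methylacetamide (THF, −78 °C) to give (E)-1-methoxy-4-(tributylstannyl)but-3-en-2-one F1, a plain β-stannyl enone of an established partner type. Coupling of F1 with 3 and ring expansion under the conditions of step 6 should give 1-(2-hydroxy-3,4-dimethoxyphenyl)-2-methoxyethan-1-one F2. Esterification with 2,4,5-trimethoxybenzoyl chloride in pyridine would give 2,3-dimethoxy-6-(2-methoxyacetyl)phenyl 2,4,5-trimethoxybenzoate F3, and a Baker–Venkataraman rearrangement (KOH, pyridine, 50 °C) would deliver 15.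

**Step 2.** The most likely failure is ionisation of the activated C4 position, or attack of chloride at the methoxy-bearing alkene carbon with allylic shift. Either is followed by loss of chloromethane and collapse to a cyclobutenedione, and decomposition on concentration is also possible. The fallback replaces the halide by an allylic carbonate; it sets out from 2 and comes back at 15. Treatment of 2 with methyl chloroformate and pyridine (CH2Cl2, 0 °C) would give 2,3-dimethoxy-4-oxocyclobut-2-en-1-yl methyl carbonate F4, which is less prone to ionise on its own. Zerovalent palladium (Pd2(dba)3, tri(2-furyl)phosphine, dioxane, 50 then 100 °C) should ionise F4 with loss of carbon dioxide, the methoxide released would activate the tin of 11 under neutral conditions, and the coupling product 12 would go on to 15 as in step 6.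

**Step 5.** The most likely failure is acylation of the enolate at oxygen, which gives an enol ester, together with cleavage of the vinyl–tin bond during activation of the acid. The fallback forms the same C–C bond by an aldol addition and adjusts the oxidation level afterwards; it sets out from 5 and 9 and comes back at 11. Formylation of 5 with N,N-dimethylformamide (THF, −78 °C) would give (E)-3-(tributylstannyl)prop-2-enal F5. Addition of the lithium enolate of 9 (LiN(SiMe3)2, THF, −78 °C) would give (E)-3-hydroxy-2-methoxy-5-(tributylstannyl)-1-(2,4,5-trimethoxyphenyl)pent-4-en-1-one F6 as a mixture of diastereomers, and oxidation with Dess–Martin periodinane buffered with NaHCO3 would give 11.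

**Step 8.** The most likely failure is oxidation that is not confined to the para pair of ring B: over-oxidation, attack on ring A or on the C2=C3 enol ether, or incomplete reaction because the chromone deactivates ring B. The fallback carries the 2'- and 5'-oxygens as benzyl ethers and ends with a hydrogenolysis; it sets out from 8 (with 6 and 3 used as in the main route) and comes back at 18.
- Commercial 2-methoxybenzene-1,4-diol would be benzylated (BnBr, K2CO3, DMF) to 1,4-bis(benzyloxy)-2-methoxybenzene F7.
- Acylation of F7 with 8 under a mild Lewis acid (SnCl4, CH2Cl2, −20 °C) would give 1-[2,5-bis(benzyloxy)-4-methoxyphenyl]-2-methoxyethan-1-one F8.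
- Acylation of F8 as in step 5 would give (E)-1-[2,5-bis(benzyloxy)-4-methoxyphenyl]-2-methoxy-5-(tributylstannyl)pent-4-ene-1,3-dione F9.
- Coupling of F9 with 3 as in step 6 would give 1-[2,5-bis(benzyloxy)-4-methoxyphenyl]-3-(2-hydroxy-3,4-dimethoxyphenyl)-2-methoxypropane-1,3-dione F10.
- Cyclodehydration (p-TsOH, toluene, 80 °C) would give 2-[2,5-bis(benzyloxy)-4-methoxyphenyl]-3,7,8-trimethoxy-4H-chromen-4-one F11, identical with A8.
- Hydrogenolysis (H2, 10% palladium on carbon, EtOAc) would give 18.

**Step 4.** The most likely failure is loss of carbon monoxide from the methoxyacetyl cation, which would alkylate the arene with a methoxymethyl cation instead of acylating it; demethylation ortho to the new ketone by AlCl3 is the second concern. The fallback makes the aryl–carbonyl bond from an aryllithium; it sets out from 7 and comes back at 9. Bromination of 7 (N-bromosuccinimide, MeCN, 0 °C) would give 1-bromo-2,4,5-trimethoxybenzene F12. Bromine–lithium exchange (n-BuLi, THF, −78 °C) and addition to N,2-dimethoxy-N-methylacetamide would give 9.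

## Further compounds

F1 | step 6 | (E)-1-methoxy-4-(tributylstannyl)but-3-en-2-one | COCC(=O)/C=C/[Sn](CCCC)(CCCC)CCCC
F2 | step 6 | 1-(2-hydroxy-3,4-dimethoxyphenyl)-2-methoxyethan-1-one | COCC(=O)c1ccc(OC)c(OC)c1O
F3 | step 6 | 2,3-dimethoxy-6-(2-methoxyacetyl)phenyl 2,4,5-trimethoxybenzoate | COCC(=O)c1ccc(OC)c(OC)c1OC(=O)c1cc(OC)c(OC)cc1OC
F4 | step 2 | 2,3-dimethoxy-4-oxocyclobut-2-en-1-yl methyl carbonate (racemic) | COC(=O)OC1C(OC)=C(OC)C1=O
F5 | step 5 | (E)-3-(tributylstannyl)prop-2-enal | CCCC[Sn](CCCC)(CCCC)/C=C/C=O
F6 | step 5 | (E)-3-hydroxy-2-methoxy-5-(tributylstannyl)-1-(2,4,5-trimethoxyphenyl)pent-4-en-1-one (mixture of diastereomers) | CCCC[Sn](CCCC)(CCCC)/C=C/C(O)C(OC)C(=O)c1cc(OC)c(OC)cc1OC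
F7 | step 8 | 1,4-bis(benzyloxy)-2-methoxybenzene | COc1cc(OCc2ccccc2)ccc1OCc1ccccc1
F8 | step 8 | 1-[2,5-bis(benzyloxy)-4-methoxyphenyl]-2-methoxyethan-1-one | COCC(=O)c1cc(OCc2ccccc2)c(OC)cc1OCc1ccccc1
F9 | step 8 | (E)-1-[2,5-bis(benzyloxy)-4-methoxyphenyl]-2-methoxy-5-(tributylstannyl)pent-4-ene-1,3-dione (racemic, enolisable) | CCCC[Sn](CCCC)(CCCC)/C=C/C(=O)C(OC)C(=O)c1cc(OCc2ccccc2)c(OC)cc1OCc1ccccc1
F10 | step 8 | 1-[2,5-bis(benzyloxy)-4-methoxyphenyl]-3-(2-hydroxy-3,4-dimethoxyphenyl)-2-methoxypropane-1,3-dione (racemic, enolisable) | COc1ccc(C(=O)C(OC)C(=O)c2cc(OCc3ccccc3)c(OC)cc2OCc2ccccc2)c(O)c1OC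
F11 | step 8 | 2-[2,5-bis(benzyloxy)-4-methoxyphenyl]-3,7,8-trimethoxy-4H-chromen-4-one | COc1cc(OCc2ccccc2)c(-c2oc3c(OC)c(OC)ccc3c(=O)c2OC)cc1OCc1ccccc1
F12 | step 4 | 1-bromo-2,4,5-trimethoxybenzene | COc1cc(OC)c(OC)cc1Br
A1 | alternative 1 | 4-methoxy-2-(tert-butyldimethylsiloxy)furan | COc1coc(O[Si](C)(C)C(C)(C)C)c1
A2 | alternative 1 | 2-ethynyl-3,7,8-trimethoxy-4H-chromen-4-one | C#Cc1oc2c(OC)c(OC)ccc2c(=O)c1OC
A3 | alternative 1 | 2-[2-(tert-butyldimethylsiloxy)-5-hydroxy-4-methoxyphenyl]-3,7,8-trimethoxy-4H-chromen-4-one | COc1cc(O[Si](C)(C)C(C)(C)C)c(-c2oc3c(OC)c(OC)ccc3c(=O)c2OC)cc1O
A4 | alternative 2 | 1-iodo-3,4-dimethoxy-2-(methoxymethoxy)benzene | COCOc1c(I)ccc(OC)c1OC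
A5 | alternative 2 | 1-[3,4-dimethoxy-2-(methoxymethoxy)phenyl]-2-methoxy-3-(2,4,5-trimethoxyphenyl)propane-1,3-dione (racemic, enolisable) | COCOc1c(C(=O)C(OC)C(=O)c2cc(OC)c(OC)cc2OC)ccc(OC)c1OC
A6 | alternative 3 | 2-hydroxy-3,4-dimethoxybenzaldehyde | COc1ccc(C=O)c(O)c1OC
A7 | alternative 3 | 1,4-bis(benzyloxy)-2-methoxy-5-(methoxyethynyl)benzene | COC#Cc1cc(OCc2ccccc2)c(OC)cc1OCc1ccccc1
A8 | alternative 3 | 2-[2,5-bis(benzyloxy)-4-methoxyphenyl]-3,7,8-trimethoxy-4H-chromen-4-one | COc1cc(OCc2ccccc2)c(-c2oc3c(OC)c(OC)ccc3c(=O)c2OC)cc1OCc1ccccc1
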